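**Assumption:** Diplotrin B is an achiral, planar flavone with no stereocentre, so the "single enantiomer" is fixed by constitution alone; the only stereocentres in the route are the two racemic ones of the transient intermediate 4, erased in the same flask.

## Retrosynthetic overview

1. Last bond: the C3–O–CH3 ether, made on the unprotected 3,3'-dihydroxyflavone, with O3 distinguished from the ring B phenol by a carbonyl-O-methylated flavylium relay (proposed new C–O chemistry).
2. Ring C: the O1–C2 and C3–O bonds come from Algar–Flynn–Oyamada oxidative cyclisation of a 2'-hydroxychalcone.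
3. Chalcone: Claisen–Schmidt union of 2'-hydroxy-3',4'-dimethoxyacetophenone and isovanillin, both cheap and commercial.
4. Ring order: rings A and B are bought with all oxygens in place; ring C is the only ring formed (step 2); no protecting groups.

## Route

Step 1
Reactants: 1 ketone 2'-hydroxy-3',4'-dimethoxyacetophenone [1-(2-hydroxy-3,4-dimethoxyphenyl)ethan-1-one]; 2 isovanillin (3-hydroxy-4-methoxybenzaldehyde)
Product: 3 chalcone (E)-1-(2-hydroxy-3,4-dimethoxyphenyl)-3-(3-hydroxy-4-methoxyphenyl)prop-2-en-1-one
Conditions: KOH (50% aq., 6 equiv), EtOH, 0 °C → rt, 48 h; then 2 M HCl, 0 °C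
Reagents that add atoms: none
Why: Claisen–Schmidt (crossed aldol) condensation, in which the enolate of 1 adds to 2 (its phenoxide is meta to the formyl group and does not deactivate it) and E1cB dehydration gives the conjugated E-enone as the thermodynamic isomer; no stereocentre is formed.

Step 2
Reactants: 3 chalcone (E)-1-(2-hydroxy-3,4-dimethoxyphenyl)-3-(3-hydroxy-4-methoxyphenyl)prop-2-en-1-one
Product: 5 flavonol 3,3'-dihydroxy-4',7,8-trimethoxyflavone [3-hydroxy-2-(3-hydroxy-4-methoxyphenyl)-7,8-dimethoxy-4H-chromen-4-one], via racemic trans-dihydroflavonol 4 (not isolated)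
Conditions: 30% aq. H2O2 (3 equiv), 2 M aq. NaOH (6 equiv), MeOH, 0 °C → rt, 4 h; then 2 M HCl
Reagents that add atoms: hydrogen peroxide, OO
Why: Algar–Flynn–Oyamada reaction, in which the 2'-phenoxide closes ring C by 6-endo oxa-Michael addition (O1–C2 bond) while alkaline H2O2 oxygenates C3 and then dehydrogenates 4; flavonol rather than aurone is expected because ring A has no 6'-substituent, and the two racemic stereocentres of 4 are erased on aromatisation.

Step 3
Reactants: 5 flavonol 3,3'-dihydroxy-4',7,8-trimethoxyflavone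
Product: 9 diplotrin B [2-(3-hydroxy-4-methoxyphenyl)-3,7,8-trimethoxy-4H-chromen-4-one], via 3-hydroxy-4-methoxyflavylium triflate 6 (not isolated), via 4-methoxy-3-oxidoflavylium betaine 7 (not isolated), via 3,4-dimethoxyflavylium triflate 8 (not isolated)
Conditions: MeOTf (2.2 equiv), 2,6-di-tert-butyl-4-methylpyridine (1.2 equiv), CH2Cl2, −20 °C → rt, 3 h; then n-Bu4NI (1.5 equiv), rt, 1 h
Reagents that add atoms: methyl trifluoromethanesulfonate (MeOTf), COS(=O)(=O)C(F)(F)F
Why: Proposed new method: a base-free carbonyl-O-methylation/flavylium relay for chemoselective 3-O-methylation (SN2 O-alkylation, no stereocentre) – MeOTf first methylates the pyranone C4=O, by far the most basic and nucleophilic oxygen of neutral 5, to give 6, whose 3-OH is then acidic enough (estimated pKa below 5) for the hindered pyridine to remove while the ring B phenol (pKa about 10) stays protonated and non-nucleophilic; betaine 7 is O-methylated to 8 and iodide removes only the oxocarbenium-type O4-methyl, restoring the 4-pyranone of 9; the closest known reaction types are the MeOTf/base conversion of 3-hydroxy-4-pyranones into 4-methoxy-3-oxidopyrylium ylides and the nucleophilic O-dealkylation of 4-alkoxypyrylium salts.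

## Compound list

1 | 2'-hydroxy-3',4'-dimethoxyacetophenone [1-(2-hydroxy-3,4-dimethoxyphenyl)ethan-1-one] | CC(=O)c1ccc(OC)c(OC)c1O | starting material
2 | isovanillin (3-hydroxy-4-methoxybenzaldehyde) | COc1ccc(C=O)cc1O | starting material
3 | (E)-1-(2-hydroxy-3,4-dimethoxyphenyl)-3-(3-hydroxy-4-methoxyphenyl)prop-2-en-1-one | COc1ccc(/C=C/C(=O)c2ccc(OC)c(OC)c2O)cc1O | intermediate
4 | racemic trans-(2R*,3R*)-3-hydroxy-2-(3-hydroxy-4-methoxyphenyl)-7,8-dimethoxychroman-4-one (one enantiomer of the racemate drawn) | O[C@@H]1[C@@H](c2ccc(OC)c(O)c2)Oc2c(OC)c(OC)ccc2C1=O | intermediate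
5 | 3-hydroxy-2-(3-hydroxy-4-methoxyphenyl)-7,8-dimethoxy-4H-chromen-4-one (3,3'-dihydroxy-4',7,8-trimethoxyflavone) | COc1ccc(-c2oc3c(OC)c(OC)ccc3c(=O)c2O)cc1O | intermediate
6 | 3-hydroxy-2-(3-hydroxy-4-methoxyphenyl)-4,7,8-trimethoxychromenylium trifluoromethanesulfonate (3-hydroxy-4-methoxyflavylium triflate) | COc1ccc(-c2[o+]c3c(OC)c(OC)ccc3c(OC)c2O)cc1O.[O-]S(=O)(=O)C(F)(F)F | intermediate
7 | 2-(3-hydroxy-4-methoxyphenyl)-4,7,8-trimethoxychromenylium-3-olate (4-methoxy-3-oxidoflavylium betaine) | COc1ccc(-c2[o+]c3c(OC)c(OC)ccc3c(OC)c2[O-])cc1O | intermediate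
8 | 2-(3-hydroxy-4-methoxyphenyl)-3,4,7,8-tetramethoxychromenylium trifluoromethanesulfonate (3,4-dimethoxyflavylium triflate) | COc1ccc(-c2[o+]c3c(OC)c(OC)ccc3c(OC)c2OC)cc1O.[O-]S(=O)(=O)C(F)(F)F | intermediate
9 | diplotrin B [2-(3-hydroxy-4-methoxyphenyl)-3,7,8-trimethoxy-4H-chromen-4-one] | COc1ccc(-c2oc3c(OC)c(OC)ccc3c(=O)c2OC)cc1O | target

## Step count and risks

Total step count: 3. Longest linear sequence: 3 steps (1 or 2 → 3 → 5 → 9).

Steps most likely to fail, most risky first:

Step 3 (the proposed relay methylation). The risks are slow methylation of the neutral ring B phenol by excess MeOTf, side reactions of betaine 7 (cycloaddition or dimerisation), and incomplete removal of the O4-methyl. The fallback uses only known chemistry and replaces reagent-controlled selectivity by a protecting group; it sets out from chalcone 3 and comes back at 9. The non-chelated ring B phenol of 3 is benzylated selectively (BnBr 1.05 equiv, K2CO3, acetone, reflux; the 2'-OH is hydrogen-bonded to the ketone and stays free) to give (E)-3-(3-benzyloxy-4-methoxyphenyl)-1-(2-hydroxy-3,4-dimethoxyphenyl)prop-2-en-1-one F1. Algar–Flynn–Oyamada cyclisation under the step 2 conditions gives 2-(3-benzyloxy-4-methoxyphenyl)-3-hydroxy-7,8-dimethoxy-4H-chromen-4-one F2. Its only free hydroxyl is methylated (MeI, K2CO3, acetone, reflux) to 2-(3-benzyloxy-4-methoxyphenyl)-3,7,8-trimethoxy-4H-chromen-4-one F3. Hydrogenolysis (H2, Pd/C, EtOAc–MeOH, rt) then gives 9.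

Step 2 (oxidative cyclisation with a free ring B phenol). The risks are oxidative degradation of the electron-rich phenoxide, stalling at dihydroflavonol 4, and low recovery. The fallback separates ring closure from C3 oxygenation; it sets out from chalcone 3 and comes back at 5. Catalytic I2 in DMSO at 120 °C closes ring C without oxygenating C3 and gives the flavone 2-(3-hydroxy-4-methoxyphenyl)-7,8-dimethoxy-4H-chromen-4-one F4. C3 is then deprotonated with LiN(iPr)2 (3 equiv, THF, −78 °C; one equivalent is consumed by the phenol) and trapped with B(OMe)3 as dimethyl [2-(3-hydroxy-4-methoxyphenyl)-7,8-dimethoxy-4-oxo-4H-chromen-3-yl]boronate F5. Oxidation of the C–B bond in the same flask (H2O2, AcOH, 0 °C → rt) gives 5, which goes on to step 3.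

Step 1 (hydroxide aldol with two free phenols). The risks are slow or incomplete condensation of the doubly deprotonated partners and partial cyclisation to flavanone on work-up. The fallback changes the C–C bond-forming mode from hydroxide aldol to amine (enamine/iminium) condensation and the isolated intermediate from chalcone to flavanone; it sets out from 1 and 2 and comes back at 3. Pyrrolidine (1.5 equiv) in MeOH at 65 °C gives, by Mannich-type condensation and oxa-Michael closure, the racemic flavanone 2-(3-hydroxy-4-methoxyphenyl)-7,8-dimethoxychroman-4-one F6. F6 is put into the NaOH/MeOH of step 2, where retro-oxa-Michael opening regenerates the phenoxide of 3 in the flask before H2O2 is added, so the route continues to 5 unchanged.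

## Further compounds

F1 | step 3 | (E)-3-(3-benzyloxy-4-methoxyphenyl)-1-(2-hydroxy-3,4-dimethoxyphenyl)prop-2-en-1-one | COc1ccc(/C=C/C(=O)c2ccc(OC)c(OC)c2O)cc1OCc1ccccc1
F2 | step 3 | 2-(3-benzyloxy-4-methoxyphenyl)-3-hydroxy-7,8-dimethoxy-4H-chromen-4-one | COc1ccc(-c2oc3c(OC)c(OC)ccc3c(=O)c2O)cc1OCc1ccccc1
F3 | step 3 | 2-(3-benzyloxy-4-methoxyphenyl)-3,7,8-trimethoxy-4H-chromen-4-one | COc1ccc(-c2oc3c(OC)c(OC)ccc3c(=O)c2OC)cc1OCc1ccccc1
F4 | step 2 | 2-(3-hydroxy-4-methoxyphenyl)-7,8-dimethoxy-4H-chromen-4-one | COc1ccc(-c2cc(=O)c3ccc(OC)c(OC)c3o2)cc1O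
F5 | step 2 | dimethyl [2-(3-hydroxy-4-methoxyphenyl)-7,8-dimethoxy-4-oxo-4H-chromen-3-yl]boronate | COB(OC)c1c(-c2ccc(OC)c(O)c2)oc2c(OC)c(OC)ccc2c1=O
F6 | step 1 | racemic 2-(3-hydroxy-4-methoxyphenyl)-7,8-dimethoxychroman-4-one | COc1ccc(C2CC(=O)c3ccc(OC)c(OC)c3O2)cc1O
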